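The plan rests on closing the six-membered ring (C1–C6) at C3–C4, the bond that joins the future carbonyl carbon to the unsubstituted vinylic carbon of the C4=C5 olefin. An acyclic C3 aldehyde bearing a (Z)-alkenyl iodide at C4, in which an Ireland–Claisen rearrangement has already set the C6 stereocentre next to the C1 gem-dimethyl carbon, is cyclised by an intramolecular Nozaki–Hiyama–Kishi reaction. The step exploits the cis relationship of C4 and C6 across C4=C5 and delivers C3 as a carbinol, so the doubly allylic C6–H, γ to the later ketone, stays non-acidic while the polyene is attached by carboalumination–Negishi coupling; oxidation of C3 comes last.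

Key step: step 10

Numbering used: ring C1 (CMe2), C2 (CH2), C3 (C=O), C4 (=CH), C5 (=C–CH3), C6 (stereocentre, S); chain C7=C8–C9(CH3)=C10–C11=C12 and onward to the ester carbon.
Remark: (R,R)-ProPhenol is assumed to direct the alkynyl group to the Re face of aldehyde 7; should the sense be opposite, the enantiomeric ligand is used, the requirement being the (S)-carbinol 9.

Step 1
Reactants: 1 prop-2-yn-1-ol
Product: 3 (Z)-3-iodo-2-methylprop-2-en-1-ol, via chelated alkenylmagnesium alkoxide 2 (not isolated)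
Conditions: MeMgBr (2.5 equiv), CuI (10 mol %), THF, −10 °C → rt; then I2, −78 → 0 °C
Reagents that add atoms: methylmagnesium bromide, C[Mg]Br; iodine, II
Why: Copper-catalysed carbomagnesiation of the propargylic alkoxide is anti-selective because the alkoxide holds magnesium in a five-membered chelate, so iodinolysis of the C–Mg bond should give the (Z)-iodide with iodine cis to the CH2OH carbon (later C6).

Step 2
Reactants: 3 (Z)-3-iodo-2-methylprop-2-en-1-ol; 4 N-methoxy-N-methyl-2-(triphenylphosphoranylidene)acetamide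
Product: 6 (2E,4Z)-5-iodo-N-methoxy-N,4-dimethylpenta-2,4-dienamide, via (Z)-3-iodo-2-methylprop-2-enal 5 (not isolated)
Conditions: MnO2, CH2Cl2, rt; filter; then 4, CH2Cl2, rt
Reagents that add atoms: none
Why: Allylic oxidation followed by Wittig olefination with the stabilised amide ylide should give the (2E)-dienamide; the configurationally labile (Z)-iodoenal is trapped without isolation, and the amide product cannot react with a second equivalent of ylide.

Step 3
Reactants: 6 (2E,4Z)-5-iodo-N-methoxy-N,4-dimethylpenta-2,4-dienamide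
Product: 7 (2E,4Z)-5-iodo-4-methylpenta-2,4-dienal
Conditions: i-Bu2AlH, THF, −78 °C; aq. potassium sodium tartrate
Reagents that add atoms: none
Why: Weinreb amide reduction stops at the chelated aluminium hemiaminal, which releases the dienal only on work-up.

Step 4
Reactants: 7 (2E,4Z)-5-iodo-4-methylpenta-2,4-dienal; 8 ethynyltrimethylsilane
Product: 9 (3S,4E,6Z)-7-iodo-6-methyl-1-(trimethylsilyl)hepta-4,6-dien-1-yn-3-ol
Conditions: Me2Zn, (R,R)-ProPhenol (10 mol %), Ph3P=O (20 mol %), toluene, 4 °C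
Reagents that add atoms: none
Why: Catalytic asymmetric alkynylation, in which the dinuclear zinc–ProPhenol complex delivers the zinc alkynylide to the Re face of the aldehyde, should set the (S)-carbinol whose configuration is later relayed to C6.

Step 5
Reactants: 9 (3S,4E,6Z)-7-iodo-6-methyl-1-(trimethylsilyl)hepta-4,6-dien-1-yn-3-ol; 10 2-methylpropanoic anhydride
Product: 11 (3S,4E,6Z)-7-iodo-6-methyl-1-(trimethylsilyl)hepta-4,6-dien-1-yn-3-yl 2-methylpropanoate
Conditions: Et3N, DMAP (cat.), CH2Cl2, 0 °C → rt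
Reagents that add atoms: none
Why: DMAP-catalysed acylation of the secondary alcohol, which touches no stereocentre.

Step 6
Reactants: 11 (3S,4E,6Z)-7-iodo-6-methyl-1-(trimethylsilyl)hepta-4,6-dien-1-yn-3-yl 2-methylpropanoate
Product: 14 (3S,4E)-3-[(1Z)-1-iodoprop-1-en-2-yl]-2,2-dimethyl-7-(trimethylsilyl)hept-4-en-6-ynoic acid, via silyl ketene acetal 12 (not isolated), via trimethylsilyl ester 13 (not isolated)
Conditions: LiN(i-Pr)2, Me3SiCl, THF, −78 °C → rt, then 40 °C; 1 M HCl
Reagents that add atoms: none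
Why: Ireland–Claisen rearrangement: the silyl ketene acetal (both termini methyl, so no enolate geometry issue) should rearrange suprafacially through a chair with the alkynyl group pseudo-equatorial, which forms the C1–C6 bond, transfers the carbinol chirality to C6 (S) and creates the (E)-C7=C8 olefin.

Step 7
Reactants: 14 (3S,4E)-3-[(1Z)-1-iodoprop-1-en-2-yl]-2,2-dimethyl-7-(trimethylsilyl)hept-4-en-6-ynoic acid
Product: 16 (4S,5E)-1-diazo-4-[(1Z)-1-iodoprop-1-en-2-yl]-3,3-dimethyl-8-(trimethylsilyl)oct-5-en-7-yn-2-one, via acid chloride 15 (not isolated)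
Conditions: (COCl)2, DMF (cat.), CH2Cl2, 0 °C → rt; evaporate; Me3SiCHN2, MeCN/THF, 0 °C → rt
Reagents that add atoms: (trimethylsilyl)diazomethane, C[Si](C)(C)C=[N+]=[N-]
Why: First half of an Arndt–Eistert homologation: the acid chloride has no α-hydrogen and cannot form a ketene, so it is acylated on the diazo carbon and chloride removes the silyl group.

Step 8
Reactants: 16 (4S,5E)-1-diazo-4-[(1Z)-1-iodoprop-1-en-2-yl]-3,3-dimethyl-8-(trimethylsilyl)oct-5-en-7-yn-2-one
Product: 18 (4S,5E)-4-[(1Z)-1-iodoprop-1-en-2-yl]-N-methoxy-N,3,3-trimethyl-8-(trimethylsilyl)oct-5-en-7-ynamide, via ketene 17 (not isolated)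
Conditions: PhCO2Ag (10 mol %), Et3N, MeNH(OMe)·HCl, THF, rt, dark
Reagents that add atoms: N,O-dimethylhydroxylamine hydrochloride, CNOC.Cl
Why: Silver-catalysed Wolff rearrangement: the tertiary alkyl group migrates and the ketene is captured by the amine, which should make C2 a CH2 group and C3 the carbonyl carbon without touching C6.

Step 9
Reactants: 18 (4S,5E)-4-[(1Z)-1-iodoprop-1-en-2-yl]-N-methoxy-N,3,3-trimethyl-8-(trimethylsilyl)oct-5-en-7-ynamide
Product: 19 (4S,5E)-4-[(1Z)-1-iodoprop-1-en-2-yl]-3,3-dimethyl-8-(trimethylsilyl)oct-5-en-7-ynal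
Conditions: i-Bu2AlH, THF, −78 °C; aq. potassium sodium tartrate
Reagents that add atoms: none
Why: Weinreb amide reduction to the aldehyde; the alkenyl iodide and silyl alkyne are inert to the hydride at this temperature.

Step 10
Reactants: 19 (4S,5E)-4-[(1Z)-1-iodoprop-1-en-2-yl]-3,3-dimethyl-8-(trimethylsilyl)oct-5-en-7-ynal
Product: 20 (4S)-3,5,5-trimethyl-4-[(1E)-4-(trimethylsilyl)but-1-en-3-yn-1-yl]cyclohex-2-en-1-ol (both C1 epimers)
Conditions: CrCl2 (6 equiv), NiCl2 (2 mol %), degassed DMSO, rt, 0.02 M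
Reagents that add atoms: none
Why: Oxidative addition of the C4–I bond to zerovalent nickel (formed from NiCl2 by CrCl2) and transmetalation give a (Z)-alkenyl species of trivalent chromium that adds to the tethered C3 aldehyde, an intramolecular Nozaki–Hiyama–Kishi reaction. The six-membered ring closes in a 6-exo-trig mode with the carbonyl oxygen exocyclic, and the alkenyl geometry is retained, so the (Z)-iodide becomes the endocyclic C4=C5 bond. The only new stereocentre, the C3 carbinol, is formed under substrate control but needs none, because it is oxidised in the last step; C6 is not touched under these neutral conditions. The step needs chemoselectivity for the alkenyl iodide over the silyl enyne and for the aldehyde as sole electrophile, which the low basicity and carbonyl selectivity of organochromium reagents secure, while the C1 gem-dimethyl group (Thorpe–Ingold effect) favours cyclisation over oligomerisation.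

Step 11
Reactants: 20 (4S)-3,5,5-trimethyl-4-[(1E)-4-(trimethylsilyl)but-1-en-3-yn-1-yl]cyclohex-2-en-1-ol
Product: 21 (4S)-4-[(1E)-but-1-en-3-yn-1-yl]-3,5,5-trimethylcyclohex-2-en-1-ol
Conditions: K2CO3 (cat.), MeOH, rt
Reagents that add atoms: none
Why: Methanolysis of the C(sp)–Si bond; with C3 as a carbinol there is no enone and hence no base-labile hydrogen at C6.

Step 12
Reactants: 22 (E)-4,4-dimethoxybut-2-enal; 23 methyl 2-(triphenylphosphoranylidene)propanoate
Product: 25 methyl (2E,4E)-2-methyl-6-oxohexa-2,4-dienoate, via dimethyl acetal 24 (not isolated)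
Conditions: CH2Cl2, rt; then 1 M HCl, THF, rt
Reagents that add atoms: water, O
Why: Wittig olefination with the stabilised α-methyl ylide should give the (E)-trisubstituted enoate, and acid hydrolysis of the acetal in the same flask unmasks the aldehyde.

Step 13
Reactants: 25 methyl (2E,4E)-2-methyl-6-oxohexa-2,4-dienoate; 26 2-(triphenylphosphoranylidene)propanal
Product: 27 methyl (2E,4E,6E)-2,7-dimethyl-8-oxoocta-2,4,6-trienoate
Conditions: toluene, 70 °C
Reagents that add atoms: none
Why: Wittig homologation with the formyl-stabilised α-methyl ylide should give the (E)-α-methyl enal, which is less electrophilic than the starting dienal and so does not react again.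

Step 14
Reactants: 27 methyl (2E,4E,6E)-2,7-dimethyl-8-oxoocta-2,4,6-trienoate
Product: 28 methyl (2E,4E,6E,8E)-9-iodo-2,7-dimethylnona-2,4,6,8-tetraenoate
Conditions: CHI3, CrCl2, THF/1,4-dioxane, 0 °C → rt
Reagents that add atoms: iodoform, IC(I)I
Why: Takai iodo-olefination: the geminal dichromium species adds to the aldehyde and eliminates to the (E)-alkenyl iodide, leaving the ester untouched.

Step 15
Reactants: 21 (4S)-4-[(1E)-but-1-en-3-yn-1-yl]-3,5,5-trimethylcyclohex-2-en-1-ol; 28 methyl (2E,4E,6E,8E)-9-iodo-2,7-dimethylnona-2,4,6,8-tetraenoate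
Product: 30 methyl (2E,4E,6E,8E,10E,12E)-13-[(1S)-4-hydroxy-2,6,6-trimethylcyclohex-2-en-1-yl]-2,7,11-trimethyltrideca-2,4,6,8,10,12-hexaenoate, via alkenylalane 29 (not isolated)
Conditions: Me3Al, Cp2ZrCl2 (25 mol %), CH2Cl2, 0 °C → rt; evaporate; then 28, ZnCl2, Pd2(dba)3 (2.5 mol %), tri(2-furyl)phosphine (10 mol %), THF, rt
Reagents that add atoms: trimethylaluminium, C[Al](C)C
Why: Zirconium-catalysed syn-methylalumination (Negishi carboalumination) should put CH3 on C9 and aluminium on C10 with (E) geometry, and after transmetalation to zinc the alkenyl metal couples with retention with the (E)-iodide under zerovalent palladium (Negishi coupling), the C3 oxygen being masked in situ as its aluminium alkoxide.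

Step 16
Reactants: 30 methyl (2E,4E,6E,8E,10E,12E)-13-[(1S)-4-hydroxy-2,6,6-trimethylcyclohex-2-en-1-yl]-2,7,11-trimethyltrideca-2,4,6,8,10,12-hexaenoate
Product: 31 methyl (2E,4E,6E,8E,10E,12E)-2,7,11-trimethyl-13-[(1S)-2,6,6-trimethyl-4-oxocyclohex-2-en-1-yl]trideca-2,4,6,8,10,12-hexaenoate
Conditions: MnO2, CH2Cl2, rt, dark
Reagents that add atoms: none
Why: MnO2 should oxidise only the allylic C3 carbinol, under neutral heterogeneous conditions that neither epimerise C6 nor isomerise the polyene, to unveil the enone.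

Compound list
1 | prop-2-yn-1-ol | C#CCO | starting material
2 | 4-methyl-2,5-dihydro-1,2-oxamagnesole (chelated (Z)-alkenylmagnesium alkoxide) | CC1=C[Mg]OC1 | intermediate
3 | (Z)-3-iodo-2-methylprop-2-en-1-ol | OC/C(C)=C\I | intermediate
4 | N-methoxy-N-methyl-2-(triphenylphosphoranylidene)acetamide | CON(C)C(=O)C=P(c1ccccc1)(c1ccccc1)c1ccccc1 | starting material
5 | (Z)-3-iodo-2-methylprop-2-enal | O=C/C(C)=C\I | intermediate
6 | (2E,4Z)-5-iodo-N-methoxy-N,4-dimethylpenta-2,4-dienamide | CON(C)C(=O)/C=C/C(C)=C\I | intermediate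
7 | (2E,4Z)-5-iodo-4-methylpenta-2,4-dienal | O=C/C=C/C(C)=C\I | intermediate
8 | ethynyltrimethylsilane | C#C[Si](C)(C)C | starting material
9 | (3S,4E,6Z)-7-iodo-6-methyl-1-(trimethylsilyl)hepta-4,6-dien-1-yn-3-ol | C[Si](C)(C)C#C[C@@H](O)/C=C/C(C)=C\I | intermediate
10 | 2-methylpropanoic anhydride | CC(C)C(=O)OC(=O)C(C)C | starting material
11 | (3S,4E,6Z)-7-iodo-6-methyl-1-(trimethylsilyl)hepta-4,6-dien-1-yn-3-yl 2-methylpropanoate | C[Si](C)(C)C#C[C@@H](OC(=O)C(C)C)/C=C/C(C)=C\I | intermediate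
12 | trimethylsilyl ketene acetal of 11 | C[Si](C)(C)C#C[C@@H](OC(O[Si](C)(C)C)=C(C)C)/C=C/C(C)=C\I | intermediate
13 | trimethylsilyl (3S,4E)-3-[(1Z)-1-iodoprop-1-en-2-yl]-2,2-dimethyl-7-(trimethylsilyl)hept-4-en-6-ynoate | C[Si](C)(C)C#C/C=C/[C@H](/C(C)=C\I)C(C)(C)C(=O)O[Si](C)(C)C | intermediate
14 | (3S,4E)-3-[(1Z)-1-iodoprop-1-en-2-yl]-2,2-dimethyl-7-(trimethylsilyl)hept-4-en-6-ynoic acid | C[Si](C)(C)C#C/C=C/[C@H](/C(C)=C\I)C(C)(C)C(=O)O | intermediate
15 | (3S,4E)-3-[(1Z)-1-iodoprop-1-en-2-yl]-2,2-dimethyl-7-(trimethylsilyl)hept-4-en-6-ynoyl chloride | C[Si](C)(C)C#C/C=C/[C@H](/C(C)=C\I)C(C)(C)C(=O)Cl | intermediate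
16 | (4S,5E)-1-diazo-4-[(1Z)-1-iodoprop-1-en-2-yl]-3,3-dimethyl-8-(trimethylsilyl)oct-5-en-7-yn-2-one | C[Si](C)(C)C#C/C=C/[C@H](/C(C)=C\I)C(C)(C)C(=O)C=[N+]=[N-] | intermediate
17 | (4S,5E)-4-[(1Z)-1-iodoprop-1-en-2-yl]-3,3-dimethyl-8-(trimethylsilyl)octa-1,5-dien-7-yn-1-one (ketene) | C[Si](C)(C)C#C/C=C/[C@H](/C(C)=C\I)C(C)(C)C=C=O | intermediate
18 | (4S,5E)-4-[(1Z)-1-iodoprop-1-en-2-yl]-N-methoxy-N,3,3-trimethyl-8-(trimethylsilyl)oct-5-en-7-ynamide | C[Si](C)(C)C#C/C=C/[C@H](/C(C)=C\I)C(C)(C)CC(=O)N(C)OC | intermediate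
19 | (4S,5E)-4-[(1Z)-1-iodoprop-1-en-2-yl]-3,3-dimethyl-8-(trimethylsilyl)oct-5-en-7-ynal | C[Si](C)(C)C#C/C=C/[C@H](/C(C)=C\I)C(C)(C)CC=O | intermediate
20 | (4S)-3,5,5-trimethyl-4-[(1E)-4-(trimethylsilyl)but-1-en-3-yn-1-yl]cyclohex-2-en-1-ol (C1 epimers) | C[Si](C)(C)C#C/C=C/[C@@H]1C(C)=CC(O)CC1(C)C | intermediate
21 | (4S)-4-[(1E)-but-1-en-3-yn-1-yl]-3,5,5-trimethylcyclohex-2-en-1-ol (C1 epimers) | C#C/C=C/[C@@H]1C(C)=CC(O)CC1(C)C | intermediate
22 | (E)-4,4-dimethoxybut-2-enal | COC(OC)/C=C/C=O | starting material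
23 | methyl 2-(triphenylphosphoranylidene)propanoate | COC(=O)C(C)=P(c1ccccc1)(c1ccccc1)c1ccccc1 | starting material
24 | methyl (2E,4E)-6,6-dimethoxy-2-methylhexa-2,4-dienoate | COC(=O)/C(C)=C/C=C/C(OC)OC | intermediate
25 | methyl (2E,4E)-2-methyl-6-oxohexa-2,4-dienoate | COC(=O)/C(C)=C/C=C/C=O | intermediate
26 | 2-(triphenylphosphoranylidene)propanal | CC(C=O)=P(c1ccccc1)(c1ccccc1)c1ccccc1 | starting material
27 | methyl (2E,4E,6E)-2,7-dimethyl-8-oxoocta-2,4,6-trienoate | COC(=O)/C(C)=C/C=C/C=C(C)/C=O | intermediate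
28 | methyl (2E,4E,6E,8E)-9-iodo-2,7-dimethylnona-2,4,6,8-tetraenoate | COC(=O)/C(C)=C/C=C/C=C(C)/C=C/I | intermediate
29 | (1E,3E)-dienyl(dimethyl)alane of 21, oxygen as dimethylaluminium alkoxide | C[Al](C)/C=C(C)/C=C/[C@@H]1C(C)=CC(O[Al](C)C)CC1(C)C | intermediate
30 | methyl (2E,4E,6E,8E,10E,12E)-13-[(1S)-4-hydroxy-2,6,6-trimethylcyclohex-2-en-1-yl]-2,7,11-trimethyltrideca-2,4,6,8,10,12-hexaenoate | COC(=O)/C(C)=C/C=C/C=C(C)/C=C/C=C(C)/C=C/[C@@H]1C(C)=CC(O)CC1(C)C | intermediate
31 | methyl (2E,4E,6E,8E,10E,12E)-2,7,11-trimethyl-13-[(1S)-2,6,6-trimethyl-4-oxocyclohex-2-en-1-yl]trideca-2,4,6,8,10,12-hexaenoate | COC(=O)/C(C)=C/C=C/C=C(C)/C=C/C=C(C)/C=C/[C@@H]1C(C)=CC(=O)CC1(C)C | target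

Total step count: 16. Longest linear sequence: 13 steps (steps 1–11, 15 and 16); steps 12–14 form the side branch.

Steps most likely to fail

Step 6 (Ireland–Claisen rearrangement). The slim alkynyl group may partly occupy the pseudo-axial position of the chair, giving the (Z)-enyne with inverted C6, or the base may deprotonate the doubly activated carbinol C–H; either process would erode chirality transfer and material. The fallback sets out from alcohol 9. A Johnson–Claisen rearrangement with trimethyl orthoisobutyrate (EtCO2H cat., toluene, 110 °C), in which the axial methoxy group of the ketene acetal enforces the equatorial alkynyl position, should give methyl (3S,4E)-3-[(1Z)-1-iodoprop-1-en-2-yl]-2,2-dimethyl-7-(trimethylsilyl)hept-4-en-6-ynoate F1. Reduction with i-Bu2AlH at −78 °C should give (3S,4E)-3-[(1Z)-1-iodoprop-1-en-2-yl]-2,2-dimethyl-7-(trimethylsilyl)hept-4-en-6-ynal F2. Wittig methoxymethylenation (Ph3P=CHOMe, THF) should give (4S,5E)-4-[(1Z)-1-iodoprop-1-en-2-yl]-1-methoxy-3,3-dimethyl-8-(trimethylsilyl)octa-1,5-dien-7-yne F3, and mild acid hydrolysis returns to aldehyde 19, where step 10 follows.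

Step 15 (carboalumination and Negishi coupling in one flask). Methylalumination of the hydroxy enyne may be incomplete or poorly regioselective, or organoaluminium species may attack the ester during the coupling. The fallback sets out from 21 and from 27. Carboalumination of 21 as above, followed by iodinolysis (I2, THF, −30 °C), should give (4S)-4-[(1E,3E)-4-iodo-3-methylbuta-1,3-dien-1-yl]-3,5,5-trimethylcyclohex-2-en-1-ol F4. Aldehyde 27 is converted separately by chromium-mediated stannyl-olefination (Bu3SnCHBr2, CrCl2, LiI, THF/DMF) into methyl (2E,4E,6E,8E)-2,7-dimethyl-9-(tributylstannyl)nona-2,4,6,8-tetraenoate F5. Stille coupling of the two (Pd2(dba)3, AsPh3, NMP, rt) returns to 30.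

Step 4 (asymmetric alkynylation). Facial discrimination on the extended dienal may be insufficient because of uncatalysed background addition of the zinc alkynylide. The fallback sets out from Weinreb amide 6. Addition of lithium (trimethylsilyl)acetylide (THF, −78 °C) should give (4E,6Z)-7-iodo-6-methyl-1-(trimethylsilyl)hepta-4,6-dien-1-yn-3-one F6. Noyori asymmetric transfer hydrogenation of the ynone (RuCl[(S,S)-TsDPEN](p-cymene), i-PrOH, rt; catalyst enantiomer chosen for the (S)-alcohol) returns to 9.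

Further compounds
F1 | step 6 | methyl (3S,4E)-3-[(1Z)-1-iodoprop-1-en-2-yl]-2,2-dimethyl-7-(trimethylsilyl)hept-4-en-6-ynoate | C[Si](C)(C)C#C/C=C/[C@H](/C(C)=C\I)C(C)(C)C(=O)OC
F2 | step 6 | (3S,4E)-3-[(1Z)-1-iodoprop-1-en-2-yl]-2,2-dimethyl-7-(trimethylsilyl)hept-4-en-6-ynal | C[Si](C)(C)C#C/C=C/[C@H](/C(C)=C\I)C(C)(C)C=O
F3 | step 6 | (4S,5E)-4-[(1Z)-1-iodoprop-1-en-2-yl]-1-methoxy-3,3-dimethyl-8-(trimethylsilyl)octa-1,5-dien-7-yne (C1 E/Z mixture) | C[Si](C)(C)C#C/C=C/[C@H](/C(C)=C\I)C(C)(C)C=COC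
F4 | step 15 | (4S)-4-[(1E,3E)-4-iodo-3-methylbuta-1,3-dien-1-yl]-3,5,5-trimethylcyclohex-2-en-1-ol | I/C=C(C)/C=C/[C@@H]1C(C)=CC(O)CC1(C)C
F5 | step 15 | methyl (2E,4E,6E,8E)-2,7-dimethyl-9-(tributylstannyl)nona-2,4,6,8-tetraenoate | COC(=O)/C(C)=C/C=C/C=C(C)/C=C/[Sn](CCCC)(CCCC)CCCC
F6 | step 4 | (4E,6Z)-7-iodo-6-methyl-1-(trimethylsilyl)hepta-4,6-dien-1-yn-3-one | C[Si](C)(C)C#CC(=O)/C=C/C(C)=C\I
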